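The numbers in the tables are calculated with constants of no real substance; the scatter is artificial.

You cannot make target from substrate that reads 0%, and that is where Wednesday's flask stands at 4.00 min, with target at 48% of the substrate charged after 58% at 0.333 min; call that last reading the ceiling.

| setting | Saturday's | Wednesday's | north-west | south-west | south-east |
|---|---|---|---|---|---|
| substrate | 0.20 mM | 0.20 mM | 0.20 mM | 0.20 mM | 0.20 mM |
| reagent | 0.070 mM (fed, over 15 s) | 0.80 mM (fed, over 15 s) | 0.0600 mM (fed, over 15 s) | 0.200 mM (fed, over 15 s) | 0.600 mM (fed, over 15 s) |
| initiator | 3 µM | 3 µM | 3.0 µM | 3.0 µM | 3.0 µM |
| remark | run made earlier | run made earlier |  |  |  |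
| time |  |  | 4.0 min | 4.0 min | 4.0 min |

- Saturday's (time / min: target / %, substrate / %): 1.00: 13, 74; 2.00: 14, 69; 3.00: 15, 67; 4.00: 13, 66
- Wednesday's (time / min: target / %, substrate / %): 0.333: 58, 13; 0.667: 52, 5; 1.50: 49, 3; 4.00: 48, 0

(each reading ± 1.5 percentage points)

- what was read earlier has a scatter of 1.5 percentage points, one standard deviation
- "hardly changes" means that all values lie within two and a half points (for a concentration: within two and a half percent of the largest)

- amount of target at the end, in percent of the substrate charged for north-west, south-west, south-east, in this order
- how that number moves from the first to the last of them (rises all the way / hardly changes / falls, then rises / falls all the way / rises, then falls)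

Saturday's flask, charged with less reagent than substrate, ends with target at 13% and substrate at 66%. Count turnovers there: it reads 0.371 target formed per reagent charged, both in mM, and you may call this y.

My own reckoning takes the smaller of two numbers: y times the charge, or the ceiling. Reagent is then the limiting reagent below 0.258 mM. That gives 11.1% for north-west, 37.1% for south-west and 48% for south-east.

The forecast, reasoned separately, says 12%, 39% and 47%, and rises all the way, “flattening at high dose”.

The flasks give 12.4%, 32.1% and 47.7%: the number rises all the way, as forecast, but south-west stands 6.9 percentage points below the forecast.

    reagent ⇌ dormant form (K = 15.0, k = 0.0844 /s)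
    substrate + initiating radical → capped initiator + first chain carrier (k = 2.93 × 10⁷ /M/s)
    reagent + first chain carrier ⇌ target + second chain carrier (K = 1.30, k = 3.56 × 10⁶ /M/s)
    2 first chain carrier → ended chains (k = 4.00 × 10⁶ /M/s)
    2 substrate → self-condensation product (k = 0.576 /M/s)
    initiator → 2 initiating radical (k = 0.00902 /s)
    substrate + second chain carrier → released group + first chain carrier (k = 4.34 × 10⁵ /M/s)
    target ⇌ isomer of the product (K = 1.00, k = 0.0432 /s)

Put y through the results: north-west gives 0.413, south-west 0.321 and south-east 0.159. In north-west, the half-life of target by its forward step to the isomer of the product alone is 0.27 min at 0.206 min, shorter than the 4.0 min allowed. South-west at 4.00 min holds target at 32.1% beside the isomer of the product at 31.8%, and dormant form at 0.0683 mM, a third of its reagent charge.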